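**Retrosynthetic overview**

- Both ester C–O bonds are cut first. The tiglate C–O bond comes from the key step, an Evans–Tishchenko redox esterification of a β-hydroxy ketone with tiglaldehyde, which also sets the second carbinol centre (1,3-anti) and tells the two oxygens apart; the senecioate follows by acylation.
- The cyclobutane is cut across two bonds: a transannular crossed [2+2] photocycloaddition of an 11-membered (Z,E,E)-trienone diester, steered by the tiglate-bearing allylic centre.
- The 11-membered ring is opened at the diene single bond: an intramolecular Heck reaction of a (Z)-β-iodo enone with a neopentyl vinyl group.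
- The β-hydroxy ketone comes from a Paterson boron aldol of 3,3-dimethylpent-4-en-2-one with an iodo dienal (first carbinol centre). The fragments derive from pyruvaldehyde dimethyl acetal, a Weinreb phosphonate and two Grignard reagents.
- Ring order: the 11-membered carbocycle first (Heck), then the cyclobutane, which closes the bicyclo[3.1.1]heptenone and the seven-membered ring in one step.

The Ipc2BCl enantiomer that directs Re-face addition of the methyl ketone enolate to the enal, giving the R carbinol, is the one used.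

Step 1
Reactants: 1 1,1-dimethoxypropan-2-one; 2 diethyl {2-[methoxy(methyl)amino]-2-oxoethyl}phosphonate
Product: 3 (2E)-N,4,4-trimethoxy-N,3-dimethylbut-2-enamide
Conditions: NaH, THF, 0 → 25 °C
Reagents that add atoms: none
Why: Horner–Wadsworth–Emmons olefination of an activated α,α-dialkoxy ketone gives mainly the E enamide (acetal trans to the amide carbonyl, minor Z isomer removed by chromatography); no stereocentre is formed.

Step 2
Reactants: 3 (2E)-N,4,4-trimethoxy-N,3-dimethylbut-2-enamide; 4 prop-1-yn-1-ylmagnesium bromide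
Product: 5 (2E)-1,1-dimethoxy-2-methylhept-2-en-5-yn-4-one
Conditions: THF, −20 → 0 °C; then H2O
Reagents that add atoms: none
Why: Weinreb ketone synthesis; the magnesium chelate of the tetrahedral adduct survives until work-up, so the alkynyl Grignard reagent adds once and in 1,2-fashion.

Step 3
Reactants: 5 (2E)-1,1-dimethoxy-2-methylhept-2-en-5-yn-4-one
Product: 7 (2E,5Z)-6-iodo-2-methyl-4-oxohepta-2,5-dienal, via iodo dienone dimethyl acetal 6 (not isolated)
Conditions: NaI, AcOH, 25 °C, dark; aqueous Na2S2O3 wash; then crude 6, 2 M HCl, THF, 0 °C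
Reagents that add atoms: sodium iodide [Na+].[I-]; water O
Why: Conjugate hydroiodination of the ynone (iodide adds to the β-carbon and anti protonation gives the kinetic Z β-iodo enone) followed, once iodide is washed out so that it cannot reduce the ene-dicarbonyl product, by acid hydrolysis of the acetal.

Step 4
Reactants: 8 (3-methylbut-2-en-1-yl)magnesium chloride; 9 N-methoxy-N-methylacetamide
Product: 10 3,3-dimethylpent-4-en-2-one
Conditions: THF, −78 → 0 °C; then H2O
Reagents that add atoms: none
Why: Weinreb ketone synthesis with an allylic Grignard reagent, which reacts through its γ-carbon (cyclic SE2′ transition state) and so places the gem-dimethyl quaternary carbon next to a terminal vinyl group without over-addition.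

Step 5
Reactants: 10 3,3-dimethylpent-4-en-2-one; 7 (2E,5Z)-6-iodo-2-methyl-4-oxohepta-2,5-dienal
Product: 13 (6R,7E,10Z)-6-hydroxy-11-iodo-3,3,7-trimethyldodeca-1,7,10-triene-4,9-dione, via boron enolate 11 (not isolated), via boron aldolate 12 (not isolated)
Conditions: Ipc2BCl (enantiomer chosen for the 6R configuration of 13), Et3N, Et2O, 0 °C; 7, −78 → −20 °C; H2O2, MeOH, pH 7 buffer, 0 °C
Reagents that add atoms: none
Why: Paterson boron aldol reaction: the diisopinocampheylboron enolate of the methyl ketone (its only enolisable position) adds to the aldehyde, the most electrophilic carbonyl of 7, through a cyclic transition state in which the pinene-derived ligands select the Re face and set the 6R carbinol centre (about 90% ee expected).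

Step 6
Reactants: 13 (6R,7E,10Z)-6-hydroxy-11-iodo-3,3,7-trimethyldodeca-1,7,10-triene-4,9-dione; 14 (2E)-2-methylbut-2-enal
Product: 15 (4R,6R,7E,10Z)-4-hydroxy-11-iodo-3,3,7-trimethyl-9-oxododeca-1,7,10-trien-6-yl (2E)-2-methylbut-2-enoate
Conditions: SmI2 (30 mol %), 14 (6 equiv), THF, −10 °C, dark
Reagents that add atoms: none
Why: Evans–Tishchenko reaction: the samarium-bound hemiacetal formed from the hydroxyl group and tiglaldehyde delivers its hydride to the β-ketone through a chair-like six-membered transition state, which forms the tiglate C–O bond on the existing carbinol oxygen and sets the new 4R carbinol anti to it, while the remote dienone ketone is out of reach.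

Step 7
Reactants: 15 (4R,6R,7E,10Z)-4-hydroxy-11-iodo-3,3,7-trimethyl-9-oxododeca-1,7,10-trien-6-yl (2E)-2-methylbut-2-enoate; 16 3-methylbut-2-enoyl chloride
Product: 17 (4R,6R,7E,10Z)-11-iodo-3,3,7-trimethyl-4-[(3-methylbut-2-enoyl)oxy]-9-oxododeca-1,7,10-trien-6-yl (2E)-2-methylbut-2-enoate
Conditions: pyridine, CH2Cl2, 0 → 25 °C
Reagents that add atoms: none
Why: Acylation of the remaining hindered secondary alcohol with the acid chloride; pyridine, without a stronger nucleophilic catalyst or a trialkylamine, spares the β-iodo enone and avoids deconjugation of the acyl group through a vinylketene, and no stereocentre is touched.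

Step 8
Reactants: 17 (4R,6R,7E,10Z)-11-iodo-3,3,7-trimethyl-4-[(3-methylbut-2-enoyl)oxy]-9-oxododeca-1,7,10-trien-6-yl (2E)-2-methylbut-2-enoate
Product: 18 (1R,3R,5E,7Z,10E)-4,4,7,11-tetramethyl-3-[(3-methylbut-2-enoyl)oxy]-9-oxocycloundeca-5,7,10-trien-1-yl (2E)-2-methylbut-2-enoate
Conditions: Pd(OAc)2 (10 mol %), P(o-tol)3 (20 mol %), Ag2CO3, MeCN, 60 °C, 1 mM
Reagents that add atoms: none
Why: Intramolecular Heck reaction used as macrocyclisation: oxidative addition into the Z vinyl iodide with retention, carbopalladation of the terminal carbon of the vinyl group and β-hydride elimination (possible only toward the E disubstituted alkene) close the 11-membered ring and keep the Z geometry that holds the two reacting alkenes face to face.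

Step 9
Reactants: 18 (1R,3R,5E,7Z,10E)-4,4,7,11-tetramethyl-3-[(3-methylbut-2-enoyl)oxy]-9-oxocycloundeca-5,7,10-trien-1-yl (2E)-2-methylbut-2-enoate
Product: 19 (1R,2R,3R,5R,7S,8R)-2,6,6,9-tetramethyl-5-[(3-methylbut-2-enoyl)oxy]-11-oxotricyclo[5.4.0.0^2,8]undec-9-en-3-yl (2E)-2-methylbut-2-enoate
Conditions: thioxanthen-9-one (10 mol %), 405 nm LED, degassed MeCN (1 mM), 20 °C
Reagents that add atoms: none
Why: Proposed new method: triplet-sensitised transannular crossed [2+2] photocycloaddition of an 11-membered cross-conjugated (Z,E,E)-trienone, in which energy transfer populates the dienone triplet, its terminal carbon bonds to the α-carbon of the facing enone in a six-membered closure pre-organised by the Z double bond, and the 1,4-biradical collapses to the cyclobutane (bicyclo[3.1.1]heptenone and seven-membered ring at once); the bond to the methyl-bearing alkene carbon forms anti to the allylic C–O(tigloyl) bond (Felkin–Anh-type, least allylic 1,2-strain), which fixes the four cage centres relative to the two carbinol centres, and the sensitiser is too low in triplet energy to excite the product enone; closest known reaction type: transannular enone–alkene [2+2] photocycloadditions of medium-ring dienones under direct UV irradiation.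

**Compound list**

1 | 1,1-dimethoxypropan-2-one | CC(=O)C(OC)OC | starting material
2 | diethyl {2-[methoxy(methyl)amino]-2-oxoethyl}phosphonate | CCOP(=O)(CC(=O)N(C)OC)OCC | starting material
3 | (2E)-N,4,4-trimethoxy-N,3-dimethylbut-2-enamide | CON(C)C(=O)/C=C(\C)C(OC)OC | intermediate
4 | prop-1-yn-1-ylmagnesium bromide | CC#C[Mg]Br | starting material
5 | (2E)-1,1-dimethoxy-2-methylhept-2-en-5-yn-4-one | CC#CC(=O)/C=C(\C)C(OC)OC | intermediate
6 | (2E,5Z)-6-iodo-1,1-dimethoxy-2-methylhepta-2,5-dien-4-one | COC(OC)/C(C)=C/C(=O)/C=C(/C)I | intermediate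
7 | (2E,5Z)-6-iodo-2-methyl-4-oxohepta-2,5-dienal | O=C/C(C)=C/C(=O)/C=C(/C)I | intermediate
8 | (3-methylbut-2-en-1-yl)magnesium chloride | CC(C)=CC[Mg]Cl | starting material
9 | N-methoxy-N-methylacetamide | CC(=O)N(C)OC | starting material
10 | 3,3-dimethylpent-4-en-2-one | CC(=O)C(C)(C)C=C | intermediate
11 | [(3,3-dimethylpenta-1,4-dien-2-yl)oxy]di(isopinocampheyl)borane, Ipc groups from one enantiomer of α-pinene (their stereocentres left unspecified in the SMILES of 11 and 12) | C=C(OB(C1CC2CC(C1C)C2(C)C)C1CC2CC(C1C)C2(C)C)C(C)(C)C=C | intermediate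
12 | O-di(isopinocampheyl)boryl derivative of 13 (boron aldolate) | C=CC(C)(C)C(=O)C[C@@H](OB(C1CC2CC(C1C)C2(C)C)C1CC2CC(C1C)C2(C)C)/C(C)=C/C(=O)/C=C(/C)I | intermediate
13 | (6R,7E,10Z)-6-hydroxy-11-iodo-3,3,7-trimethyldodeca-1,7,10-triene-4,9-dione | O[C@@H](/C(C)=C/C(=O)/C=C(/C)I)CC(=O)C(C)(C)C=C | intermediate
14 | (2E)-2-methylbut-2-enal (tiglaldehyde) | C/C=C(\C)C=O | starting material
15 | (4R,6R,7E,10Z)-4-hydroxy-11-iodo-3,3,7-trimethyl-9-oxododeca-1,7,10-trien-6-yl (2E)-2-methylbut-2-enoate | C/C=C(\C)C(=O)O[C@@H](/C(C)=C/C(=O)/C=C(/C)I)C[C@@H](O)C(C)(C)C=C | intermediate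
16 | 3-methylbut-2-enoyl chloride | CC(C)=CC(=O)Cl | starting material
17 | (4R,6R,7E,10Z)-11-iodo-3,3,7-trimethyl-4-[(3-methylbut-2-enoyl)oxy]-9-oxododeca-1,7,10-trien-6-yl (2E)-2-methylbut-2-enoate | C/C=C(\C)C(=O)O[C@@H](/C(C)=C/C(=O)/C=C(/C)I)C[C@@H](OC(=O)C=C(C)C)C(C)(C)C=C | intermediate
18 | (1R,3R,5E,7Z,10E)-4,4,7,11-tetramethyl-3-[(3-methylbut-2-enoyl)oxy]-9-oxocycloundeca-5,7,10-trien-1-yl (2E)-2-methylbut-2-enoate | C/C=C(\C)C(=O)O[C@@H]1C[C@@H](OC(=O)C=C(C)C)C(C)(C)/C=C/C(C)=C\C(=O)/C=C/1C | intermediate
19 | (1R,2R,3R,5R,7S,8R)-2,6,6,9-tetramethyl-5-[(3-methylbut-2-enoyl)oxy]-11-oxotricyclo[5.4.0.0^2,8]undec-9-en-3-yl (2E)-2-methylbut-2-enoate | C/C=C(\C)C(=O)O[C@@H]1C[C@@H](OC(=O)C=C(C)C)C(C)(C)[C@@H]2[C@H]3C(=O)C=C(C)[C@@H]2[C@]31C | target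

**Step count and risks**

Total step count: 9. Longest linear sequence: 8 (steps 1, 2, 3, 5, 6, 7, 8, 9).

The three steps most likely to fail:

Step 6 (Evans–Tishchenko). The ketone sits next to a quaternary carbon, so hydride transfer may be slow; divalent samarium could reduce the iodo enone before it is converted to the trivalent catalyst; the tiglate could migrate. Fallback, from 13 back to 15: hydroxyl-directed anti reduction with Me4NBH(OAc)3 in MeCN/AcOH at −25 °C (Evans–Saksena) gives the anti diol (2Z,5E,7R,9R)-7,9-dihydroxy-2-iodo-6,10,10-trimethyldodeca-2,5,11-trien-4-one F1. The less hindered allylic hydroxyl of F1 is then acylated selectively with (2E)-2-methylbut-2-enoyl chloride and 2,4,6-collidine at −40 °C to give 15; the neopentyl hydroxyl stays free.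

Step 8 (Heck macrocyclisation). Oligomers may form, zerovalent palladium may ionise the allylic tiglate, and the Z iodo enone may isomerise. Fallback, from 17 back to 18: cross-metathesis of the terminal vinyl group with vinylboronic acid pinacol ester (second-generation Hoveyda–Grubbs catalyst, CH2Cl2, 40 °C) gives the alkenyl boronate (1E,4R,6R,7E,10Z)-11-iodo-3,3,7-trimethyl-4-[(3-methylbut-2-enoyl)oxy]-9-oxo-1-(4,4,5,5-tetramethyl-1,3,2-dioxaborolan-2-yl)dodeca-1,7,10-trien-6-yl (2E)-2-methylbut-2-enoate F2. An intramolecular Suzuki–Miyaura coupling (Pd(PPh3)4, K3PO4, aqueous THF, 1 mM, 50 °C) then closes the ring to 18 with retention at both alkenes.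

Step 9 (the proposed new photocycloaddition). Possible failures are the straight, five–four–six fused adduct instead of the crossed one, attack on the wrong face, a thermal 2H-pyran valence isomer of the Z dienone, and a secondary 1,3-acyl shift of the product enone. Fallback with known chemistry, from 15 back to 19: the Heck closure of step 8 is run on the hydroxy ester 15 to give the macrocyclic alcohol (1R,3R,5E,7Z,10E)-3-hydroxy-4,4,7,11-tetramethyl-9-oxocycloundeca-5,7,10-trien-1-yl (2E)-2-methylbut-2-enoate F3. F3 is irradiated directly (Pyrex-filtered medium-pressure mercury lamp, about 350 nm, benzene, 1 mM), the classical enone–alkene [2+2] protocol, to give the cage alcohol (1R,2R,3R,5R,7S,8R)-5-hydroxy-2,6,6,9-tetramethyl-11-oxotricyclo[5.4.0.0^2,8]undec-9-en-3-yl (2E)-2-methylbut-2-enoate F4. Regio- and stereoisomers are separated at this polar stage, and acylation of F4 with 16 under the step 7 conditions gives 19.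

Further compounds
F1 | step 6 | (2Z,5E,7R,9R)-7,9-dihydroxy-2-iodo-6,10,10-trimethyldodeca-2,5,11-trien-4-one | O[C@@H](/C(C)=C/C(=O)/C=C(/C)I)C[C@@H](O)C(C)(C)C=C
F2 | step 8 | (1E,4R,6R,7E,10Z)-11-iodo-3,3,7-trimethyl-4-[(3-methylbut-2-enoyl)oxy]-9-oxo-1-(4,4,5,5-tetramethyl-1,3,2-dioxaborolan-2-yl)dodeca-1,7,10-trien-6-yl (2E)-2-methylbut-2-enoate | C/C=C(\C)C(=O)O[C@@H](/C(C)=C/C(=O)/C=C(/C)I)C[C@@H](OC(=O)C=C(C)C)C(C)(C)/C=C/B1OC(C)(C)C(C)(C)O1
F3 | step 9 | (1R,3R,5E,7Z,10E)-3-hydroxy-4,4,7,11-tetramethyl-9-oxocycloundeca-5,7,10-trien-1-yl (2E)-2-methylbut-2-enoate | C/C=C(\C)C(=O)O[C@@H]1C[C@@H](O)C(C)(C)/C=C/C(C)=C\C(=O)/C=C/1C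
F4 | step 9 | (1R,2R,3R,5R,7S,8R)-5-hydroxy-2,6,6,9-tetramethyl-11-oxotricyclo[5.4.0.0^2,8]undec-9-en-3-yl (2E)-2-methylbut-2-enoate | C/C=C(\C)C(=O)O[C@@H]1C[C@@H](O)C(C)(C)[C@@H]2[C@H]3C(=O)C=C(C)[C@@H]2[C@]31C
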